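**Retrosynthetic overview**

- The target is a (2S)-flavanone. The plan rests on C8–H of ring A, the one aromatic position flanked by the ring oxygen O1 and the C7 methoxy oxygen; the C8 methoxy group is therefore disconnected to C8–H and its C8–O bond is made late by directed lithiation, borylation and oxidation.
- During that step the C4 ketone is stored as a (4S)-silyl ether and the ring B phenol as a triisopropylsilyl ether; O-methylation, C4 desilylation, oxidation and phenol release finish the synthesis.
- C2 is set by transfer-hydrogenative kinetic resolution of the racemic 7-methoxyflavanone, which delivers the (2S,4S)-cis-alcohol.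
- Ring C is the only ring formed (oxa-Michael closure of a 2'-hydroxychalcone from a Claisen–Schmidt condensation); rings A and B are bought as paeonol and 3-hydroxy-4,5-dimethoxybenzaldehyde.

Key step: step 6

Remark: the stereodescriptor of the target SMILES corresponds to (2S); the C4 stereocentre carried from step 4 to step 8 is temporary and is erased by the oxidation in step 9.

**Route**

Step 1
Reactants: 1 2'-hydroxy-4'-methoxyacetophenone; 2 3-hydroxy-4,5-dimethoxybenzaldehyde
Product: 3 (E)-1-(2-hydroxy-4-methoxyphenyl)-3-(3-hydroxy-4,5-dimethoxyphenyl)prop-2-en-1-one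
Conditions: KOH (aq., excess), EtOH, rt; then aq. HCl
Reagents that add atoms: none
Why: Claisen–Schmidt aldol condensation, in which the acetophenone enolate adds to the aldehyde (its meta-phenoxide is not conjugated to the formyl group and does not switch it off) and E1cB loss of water gives the (E)-enone.

Step 2
Reactants: 3 (E)-1-(2-hydroxy-4-methoxyphenyl)-3-(3-hydroxy-4,5-dimethoxyphenyl)prop-2-en-1-one
Product: 4 rac-2-(3-hydroxy-4,5-dimethoxyphenyl)-7-methoxychroman-4-one
Conditions: NaOAc, EtOH, reflux
Reagents that add atoms: none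
Why: Base-mediated intramolecular oxa-Michael addition (6-endo-trig) of the 2'-phenoxide to the enone closes ring C and creates C2 as a racemate; chalcone and flavanone equilibrate, so recovered chalcone can be resubmitted.

Step 3
Reactants: 4 rac-2-(3-hydroxy-4,5-dimethoxyphenyl)-7-methoxychroman-4-one; 5 triisopropylsilyl chloride
Product: 6 rac-2-(4,5-dimethoxy-3-triisopropylsilyloxyphenyl)-7-methoxychroman-4-one
Conditions: imidazole, DMF, rt
Reagents that add atoms: triisopropylsilyl chloride 5, CC(C)[Si](Cl)(C(C)C)C(C)C
Why: Imidazole-promoted silylation of the only free hydroxyl group; the bulky aryl silyl ether is chosen because it tolerates organolithium reagents and its oxygen does not direct metalation.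

Step 4
Reactants: 6 rac-2-(4,5-dimethoxy-3-triisopropylsilyloxyphenyl)-7-methoxychroman-4-one
Product: 7 (2S,4S)-2-(4,5-dimethoxy-3-triisopropylsilyloxyphenyl)-7-methoxychroman-4-ol
Conditions: RuCl[(S,S)-TsDPEN](p-cymene) (cat.), HCO2H/Et3N (5:2), EtOAc, rt, stopped near half conversion
Reagents that add atoms: none
Why: Noyori asymmetric transfer hydrogenation run as a kinetic resolution: the (S,S)-catalyst sets C4 as (S) by its usual facial preference for aryl ketones, and only in the (2S)-ketone is that face the one opposite the C2 aryl group, so this enantiomer should be reduced fast to the 2,4-cis alcohol while the (2R)-ketone stays behind and can be racemised through the chalcone and recycled.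

Step 5
Reactants: 7 (2S,4S)-2-(4,5-dimethoxy-3-triisopropylsilyloxyphenyl)-7-methoxychroman-4-ol; 8 tert-butyldimethylsilyl chloride
Product: 9 (2S,4S)-4-(tert-butyldimethylsilyloxy)-2-(4,5-dimethoxy-3-triisopropylsilyloxyphenyl)-7-methoxychromane
Conditions: imidazole, DMF, rt
Reagents that add atoms: tert-butyldimethylsilyl chloride 8, CC(C)(C)[Si](C)(C)Cl
Why: Imidazole-promoted silylation of the secondary benzylic alcohol under non-acidic conditions that cannot ionise the electron-rich C4 position; the silyl ether stores the future ketone so that ring C offers no enolisable or electrophilic site to the organolithium.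

Step 6
Reactants: 9 (2S,4S)-4-(tert-butyldimethylsilyloxy)-2-(4,5-dimethoxy-3-triisopropylsilyloxyphenyl)-7-methoxychromane; 10 trimethyl borate; 11 hydrogen peroxide
Product: 14 (2S,4S)-4-(tert-butyldimethylsilyloxy)-2-(4,5-dimethoxy-3-triisopropylsilyloxyphenyl)-7-methoxychroman-8-ol, via C8-aryllithium 12 (not isolated), via lithium aryltrimethoxyborate 13 (not isolated)
Conditions: n-BuLi (slight excess), TMEDA, Et2O, 0 °C; B(OMe)3, −78 °C to rt; AcOH, 30% aq. H2O2, 0 °C to rt
Reagents that add atoms: hydrogen peroxide 11, OO (the C8 oxygen); trimethyl borate 10, COB(OC)OC (its boron stays only in 13); n-butyllithium, [Li]CCCC (its lithium stays only in 12 and 13)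
Why: n-BuLi·TMEDA is held by the lone pairs of O1 and the C7 methoxy oxygen and removes the C8 proton, the only proton in the molecule that is ortho to two oxygen substituents on one ring; aryllithium 12 adds to B(OMe)3 to give ate complex 13, and after acidification hydroperoxide adds to boron, the aryl group shifts from boron to oxygen and hydrolysis of the aryl borate frees the phenol. The closest known reaction type is the directed ortho-metalation of 1,3-dialkoxybenzenes at the shared ortho position followed by borate trapping and peroxide oxidation, the standard hydroxylation of an aryllithium. No ring is closed and no stereocentre is formed; C2 and C4 stay untouched because the ketone is stored as a silyl ether, so there is no enolisable or β-aryloxy carbonyl unit that base could open. The step needs C8 to be metalated in preference to C6 and C5 of ring A, C2' and C6' of ring B and the benzylic C2–H: C6 and C6' have only one ortho oxygen, C5 has none, C2' is screened by the triisopropylsilyl group whose oxygen is too hindered to bind lithium, and the sp3 C2–H is kinetically slower than a doubly activated aryl C–H. A small excess of base at 0 °C and the weakly acidic oxidation should keep both silyl ethers intact.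

Step 7
Reactants: 14 (2S,4S)-4-(tert-butyldimethylsilyloxy)-2-(4,5-dimethoxy-3-triisopropylsilyloxyphenyl)-7-methoxychroman-8-ol; 15 iodomethane
Product: 16 (2S,4S)-4-(tert-butyldimethylsilyloxy)-2-(4,5-dimethoxy-3-triisopropylsilyloxyphenyl)-7,8-dimethoxychromane
Conditions: MeI, K2CO3, acetone, 50 °C
Reagents that add atoms: iodomethane 15, CI
Why: Williamson O-methylation (SN2 of the C8 phenoxide on MeI); the weak carbonate base in acetone is not expected to cleave the hindered aryl triisopropylsilyl ether.

Step 8
Reactants: 16 (2S,4S)-4-(tert-butyldimethylsilyloxy)-2-(4,5-dimethoxy-3-triisopropylsilyloxyphenyl)-7,8-dimethoxychromane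
Product: 17 (2S,4S)-2-(4,5-dimethoxy-3-triisopropylsilyloxyphenyl)-7,8-dimethoxychroman-4-ol
Conditions: HF·pyridine, pyridine, THF, 0 °C to rt
Reagents that add atoms: none
Why: Fluoride-assisted desilylation under mildly acidic, pyridine-buffered conditions, where alkyl silyl ethers are cleaved faster than aryl silyl ethers and the bulkier triisopropylsilyl group is slower still, while the buffer keeps the medium too weakly acidic to ionise the electron-rich benzylic C4–O bond.

Step 9
Reactants: 17 (2S,4S)-2-(4,5-dimethoxy-3-triisopropylsilyloxyphenyl)-7,8-dimethoxychroman-4-ol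
Product: 18 (2S)-2-(4,5-dimethoxy-3-triisopropylsilyloxyphenyl)-7,8-dimethoxychroman-4-one
Conditions: Dess–Martin periodinane, pyridine, CH2Cl2, 0 °C to rt
Reagents that add atoms: none
Why: Dess–Martin oxidation of the secondary benzylic alcohol to the aryl ketone under buffered, non-basic conditions, which erases the temporary C4 stereocentre without any enolate chemistry that could open ring C, so C2 should keep its (S) configuration.

Step 10
Reactants: 18 (2S)-2-(4,5-dimethoxy-3-triisopropylsilyloxyphenyl)-7,8-dimethoxychroman-4-one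
Product: 19 (2S)-2-(3-hydroxy-4,5-dimethoxyphenyl)-7,8-dimethoxychroman-4-one
Conditions: Bu4NF, AcOH (1 equiv each), THF, 0 °C
Reagents that add atoms: none
Why: Fluoride cleavage of the aryl silyl ether with acetic acid present to protonate the phenoxide as it forms, so that the medium never becomes basic enough for E1cB opening of the flavanone to the chalcone, which would racemise C2.

**Compound list**

1 | 2'-hydroxy-4'-methoxyacetophenone | CC(=O)c1ccc(OC)cc1O | starting material
2 | 3-hydroxy-4,5-dimethoxybenzaldehyde | COc1cc(C=O)cc(O)c1OC | starting material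
3 | (E)-1-(2-hydroxy-4-methoxyphenyl)-3-(3-hydroxy-4,5-dimethoxyphenyl)prop-2-en-1-one | COc1ccc(C(=O)/C=C/c2cc(O)c(OC)c(OC)c2)c(O)c1 | intermediate
4 | rac-2-(3-hydroxy-4,5-dimethoxyphenyl)-7-methoxychroman-4-one | COc1cc(C2CC(=O)c3ccc(OC)cc3O2)cc(O)c1OC | intermediate
5 | triisopropylsilyl chloride | CC(C)[Si](Cl)(C(C)C)C(C)C | starting material
6 | rac-2-(4,5-dimethoxy-3-triisopropylsilyloxyphenyl)-7-methoxychroman-4-one | COc1cc(C2CC(=O)c3ccc(OC)cc3O2)cc(O[Si](C(C)C)(C(C)C)C(C)C)c1OC | intermediate
7 | (2S,4S)-2-(4,5-dimethoxy-3-triisopropylsilyloxyphenyl)-7-methoxychroman-4-ol (2,4-cis) | COc1cc([C@@H]2C[C@H](O)c3ccc(OC)cc3O2)cc(O[Si](C(C)C)(C(C)C)C(C)C)c1OC | intermediate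
8 | tert-butyldimethylsilyl chloride | CC(C)(C)[Si](C)(C)Cl | starting material
9 | (2S,4S)-4-(tert-butyldimethylsilyloxy)-2-(4,5-dimethoxy-3-triisopropylsilyloxyphenyl)-7-methoxychromane | COc1cc([C@@H]2C[C@H](O[Si](C)(C)C(C)(C)C)c3ccc(OC)cc3O2)cc(O[Si](C(C)C)(C(C)C)C(C)C)c1OC | intermediate
10 | trimethyl borate | COB(OC)OC | starting material
11 | hydrogen peroxide | OO | starting material
12 | C8-lithio derivative of 9 (aryllithium) | COc1cc([C@@H]2C[C@H](O[Si](C)(C)C(C)(C)C)c3ccc(OC)c([Li])c3O2)cc(O[Si](C(C)C)(C(C)C)C(C)C)c1OC | intermediate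
13 | lithium trimethoxyborate of 9 at C8 (ate complex) | [Li+].COc1cc([C@@H]2C[C@H](O[Si](C)(C)C(C)(C)C)c3ccc(OC)c([B-](OC)(OC)OC)c3O2)cc(O[Si](C(C)C)(C(C)C)C(C)C)c1OC | intermediate
14 | (2S,4S)-4-(tert-butyldimethylsilyloxy)-2-(4,5-dimethoxy-3-triisopropylsilyloxyphenyl)-7-methoxychroman-8-ol | COc1cc([C@@H]2C[C@H](O[Si](C)(C)C(C)(C)C)c3ccc(OC)c(O)c3O2)cc(O[Si](C(C)C)(C(C)C)C(C)C)c1OC | intermediate
15 | iodomethane | CI | starting material
16 | (2S,4S)-4-(tert-butyldimethylsilyloxy)-2-(4,5-dimethoxy-3-triisopropylsilyloxyphenyl)-7,8-dimethoxychromane | COc1cc([C@@H]2C[C@H](O[Si](C)(C)C(C)(C)C)c3ccc(OC)c(OC)c3O2)cc(O[Si](C(C)C)(C(C)C)C(C)C)c1OC | intermediate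
17 | (2S,4S)-2-(4,5-dimethoxy-3-triisopropylsilyloxyphenyl)-7,8-dimethoxychroman-4-ol | COc1cc([C@@H]2C[C@H](O)c3ccc(OC)c(OC)c3O2)cc(O[Si](C(C)C)(C(C)C)C(C)C)c1OC | intermediate
18 | (2S)-2-(4,5-dimethoxy-3-triisopropylsilyloxyphenyl)-7,8-dimethoxychroman-4-one | COc1cc([C@@H]2CC(=O)c3ccc(OC)c(OC)c3O2)cc(O[Si](C(C)C)(C(C)C)C(C)C)c1OC | intermediate
19 | (2S)-2-(3-hydroxy-4,5-dimethoxyphenyl)-7,8-dimethoxychroman-4-one | COc1cc([C@@H]2CC(=O)c3ccc(OC)c(OC)c3O2)cc(O)c1OC | target

**Step count and risks**

Total step count: 10. Longest linear sequence: 10 steps (1 or 2 to 19).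

Steps most likely to fail:

1. Step 6 (directed metalation, borylation, oxidation). Lithiation may spread to C6' of ring B (ortho to the C5' methoxy group and within reach of O1) or to the benzylic C2–H, or the 2,6-disubstituted aryllithium may be trapped incompletely, so that the phenol forms as part of a mixture. Fallback, setting out from 2 and returning at 17: the C8 oxygen is bought with ring A. Claisen–Schmidt condensation of 2 with 2'-hydroxy-3',4'-dimethoxyacetophenone F1 (KOH, EtOH, rt; HCl quench) should give (E)-1-(2-hydroxy-3,4-dimethoxyphenyl)-3-(3-hydroxy-4,5-dimethoxyphenyl)prop-2-en-1-one F2. NaOAc in refluxing EtOH should close it to rac-2-(3-hydroxy-4,5-dimethoxyphenyl)-7,8-dimethoxychroman-4-one F3, and 5 with imidazole in DMF should give rac-2-(4,5-dimethoxy-3-triisopropylsilyloxyphenyl)-7,8-dimethoxychroman-4-one F4. Transfer hydrogenation of F4 with RuCl[(S,S)-TsDPEN](p-cymene) and HCO2H/Et3N, run as in step 4, should reduce the (2S)-enantiomer directly to 17, and the route continues with step 9.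

2. Step 4 (kinetic resolution). The catalyst may discriminate poorly between the enantiomers of 6, or reversible ring opening to the chalcone in the amine-containing medium may erode the enantiomeric purity of 7. Fallback, setting out from 6 and returning at 7: NaBH4 in THF/MeOH at 0 °C should reduce racemic 6 from the face opposite the C2 aryl group to the racemic 2,4-cis-alcohol, that is 7 together with its enantiomer (2R,4R)-2-(4,5-dimethoxy-3-triisopropylsilyloxyphenyl)-7-methoxychroman-4-ol F5. Lipase-catalysed acylation (Candida antarctica lipase B, vinyl acetate, MTBE, 30–40 °C) is expected, by the usual preference of lipases for the (R)-configured 1-arylalkanol, to convert F5 into (2R,4R)-4-acetoxy-2-(4,5-dimethoxy-3-triisopropylsilyloxyphenyl)-7-methoxychromane F6 and to leave 7. Compound 7 is separated by chromatography and rejoins the route at step 5.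

3. Step 8 (selective C4 desilylation). The aryl silyl ether may be lost together with the C4 silyl ether, or the acidic fluoride may ionise the electron-rich benzylic C4–O bond and cause elimination to the flav-3-ene. Fallback, setting out from 16 and returning at 17: Bu4NF/AcOH in THF at rt to 40 °C should remove both silyl groups and give (2S,4S)-2-(3-hydroxy-4,5-dimethoxyphenyl)-7,8-dimethoxychroman-4-ol F7. One equivalent of 5 with imidazole in DMF at 0 °C should then silylate the phenol in preference to the hindered secondary benzylic alcohol and return 17.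

**Further compounds**

F1 | step 6 | 2'-hydroxy-3',4'-dimethoxyacetophenone (purchased) | CC(=O)c1ccc(OC)c(OC)c1O
F2 | step 6 | (E)-1-(2-hydroxy-3,4-dimethoxyphenyl)-3-(3-hydroxy-4,5-dimethoxyphenyl)prop-2-en-1-one | COc1ccc(C(=O)/C=C/c2cc(O)c(OC)c(OC)c2)c(O)c1OC
F3 | step 6 | rac-2-(3-hydroxy-4,5-dimethoxyphenyl)-7,8-dimethoxychroman-4-one | COc1cc(C2CC(=O)c3ccc(OC)c(OC)c3O2)cc(O)c1OC
F4 | step 6 | rac-2-(4,5-dimethoxy-3-triisopropylsilyloxyphenyl)-7,8-dimethoxychroman-4-one | COc1cc(C2CC(=O)c3ccc(OC)c(OC)c3O2)cc(O[Si](C(C)C)(C(C)C)C(C)C)c1OC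
F5 | step 4 | (2R,4R)-2-(4,5-dimethoxy-3-triisopropylsilyloxyphenyl)-7-methoxychroman-4-ol | COc1cc([C@H]2C[C@@H](O)c3ccc(OC)cc3O2)cc(O[Si](C(C)C)(C(C)C)C(C)C)c1OC
F6 | step 4 | (2R,4R)-4-acetoxy-2-(4,5-dimethoxy-3-triisopropylsilyloxyphenyl)-7-methoxychromane | COc1cc([C@H]2C[C@@H](OC(C)=O)c3ccc(OC)cc3O2)cc(O[Si](C(C)C)(C(C)C)C(C)C)c1OC
F7 | step 8 | (2S,4S)-2-(3-hydroxy-4,5-dimethoxyphenyl)-7,8-dimethoxychroman-4-ol | COc1cc([C@@H]2C[C@H](O)c3ccc(OC)c(OC)c3O2)cc(O)c1OC
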